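Time comes first here: the chain length is asked for at 10 d, in closed flasks where the earlier runs show Q rising to a peak and then falling.

common to all: E 33 mM
- delta: L 0.37 mol%; run made earlier
- zeta: L 0.76 mol%; run made earlier
- Sunday's: L 0.5 mol%; time 10 d
- Monday's: L 1 mol%; time 10 d

| run | time / d | Q / % |
|---|---|---|
| delta | 1.25 | 48 |
| delta | 3.00 | 58 |
| delta | 4.00 | 55 |
| delta | 6.00 | 53 |
| delta | 8.00 | 46 |
| delta | 10.0 | 39 |
| zeta | 0.833 | 54 |
| zeta | 1.25 | 65 |
| zeta | 1.67 | 65 |
| zeta | 3.00 | 66 |
| zeta | 4.00 | 62 |
| zeta | 6.00 | 59 |
| zeta | 10.0 | 51 |

(scatter of a reading: 1.5 percentage points)

1. which of the two ends with the longer chains by the average number of monomer units in a chain (chains begun, living or dead) ("neither" if they lie within 10%) (Sunday's / Monday's / neither)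
2. average number of monomer units in a chain (chains begun, living or dead) at the end, Sunday's
3. average number of monomer units in a chain (chains begun, living or dead) at the end, Monday's

- the average divides the monomer in chains by the number of chains begun, living and dead together
- the numbers in the tables scatter with a standard deviation of 1.5 percentage points
- the earlier runs do not show the number of chains; that part of a forecast is a guess

The bench rule takes one chain per L charged. Its figure is the charge ratio C, the units of E charged per L charged, 200 for Sunday's and 100 for Monday's. The average length (number-average degree of polymerisation) is then C times the fraction of E standing as Q. A straight line through the last readings of delta and zeta against the logarithm of the loading puts Q at the end at 44.0% for Sunday's, whose loading lies between those of the two runs, and at 55.6% for Monday's, whose loading lies beyond zeta's. This reckoning therefore gives 88.0 for Sunday's, longer than the 55.6 for Monday's.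

The rule counts every L as begun, and the earlier runs do not show the number of chains, so that count is a guess. The peak reads at 3.00 d in delta, and zeta's plateau begins at 1.25 d. That ratio of readings, 2.40, stands near the loading ratio of 2.05, so the rise time τ is taken as inverse in L: 2.22 d for Sunday's and 1.11 d for Monday's. The asked time is 4.50 τ for Sunday's and 9.01 τ for Monday's. This reckoning takes a ratio of one as the border of the rule: delta's first reading, at 0.417 of its peak time, stands on the rise, where the rule is not offered.

The forecast names Sunday's, with 90 and 57, both higher than this reckoning. On the number of chains it says: “I assume roughly one chain per L, all begun by day 10.”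

The simulation gives Sunday's, with 91.3 for Sunday's and 51.5 for Monday's.

    E + L → Z + Q (k = 5.10 M⁻¹ h⁻¹)
    E + Z → Q + Z, rate k2*[Z]*[E] (k = 390 M⁻¹ h⁻¹)
    Q + Z → E + Z, rate k3*[Z] as long as [Q] is above zero (k = 0.910 h⁻¹)
    E → J (k = 0.0170 h⁻¹)

C times the simulated Q at the end gives 90.6 for Sunday's and 50.8 for Monday's. The neighbouring flask is Sunday's read at 4.0 d, which is 1.80 τ. Interpolating the readings at that time gives Q of 57.9%, so C gives 116. That flask gives 121, with Q at 58.9% and 3.0% of the charged L still there.

The data were computed for substances that don't exist; noise was put on by code.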